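common to all: Z 2.5 mol%
- Tuesday's: J 0.20 M; D 1 equiv; run made earlier
- Sunday's: J 0.20 M; D 2.2 equiv; run made earlier
- Monday's: J 0.40 M; D 1.5 equiv; run made earlier
- flask: J 0.20 M; D 1.50 equiv; time 20 h

| run | time / h | Q / % | J / % |
|---|---|---|---|
| Tuesday's | 2.50 | 1.0 | 98.6 |
| Tuesday's | 5.00 | 2.8 | 96.9 |
| Tuesday's | 6.00 | 4.1 | 97.2 |
| Tuesday's | 10.0 | 7.1 | 93.0 |
| Tuesday's | 12.0 | 7.8 | 90.9 |
| Tuesday's | 15.0 | 12.0 | 88.6 |
| Sunday's | 0.833 | 1.2 | 100.2 |
| Sunday's | 2.50 | 1.2 | 98.9 |
| Sunday's | 5.00 | 3.0 | 96.0 |
| Sunday's | 6.00 | 3.4 | 95.5 |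
| Sunday's | 10.0 | 7.3 | 92.6 |
| Sunday's | 12.0 | 8.4 | 90.9 |
| Sunday's | 15.0 | 10.8 | 87.5 |
| Monday's | 1.33 | 0.1 | 99.9 |
| Monday's | 2.50 | 1.4 | 97.7 |
| Monday's | 5.00 | 2.8 | 96.2 |
| Monday's | 8.00 | 6.0 | 94.5 |
| Monday's | 15.0 | 12.7 | 87.7 |

(each reading ± 0.5 percentage points)

- D is a solid; its amount is given per volume of the solution
- what was read earlier has a scatter of 0.5 percentage points, one standard deviation
- at the start none of D is in solution

- spring: doubling the dissolution coefficient of D, all else as stated
- winter: doubling the amount of Z, all else as stated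
- dusk: doubling the solubility of D, all else as stated

- amount of Q at 20 h, in percent of the J charged
- the change that raises the amount of Q at 20 h, in percent of the J charged most ("none" if none brings more than 2 percentage points) (spring / winter / dusk / none)
- amount of Q at 20 h, in percent of the J charged, after dusk

Z stands at 2.5 mol% of the J in each earlier run. D went from 1 equiv to 2.2 equiv, and Q at 15.0 h read 12.0 % and 10.8 %, a gap of 1.2 percentage points against a scatter of 0.5 points. Monday's run doubled J, and Z with it, and read 12.7 %. That percentage, close to the other two, can mean first order in J, or a rate of Q that follows Z. The reckoning here takes the second reading. The mean Q at that time, 11.8 %, gives as a reading 3.17 h: this is the turnover time τ, the hours one charged Z needs on average over that stretch to deliver one Q.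

The ladder starts with a lag, taken here as the dissolving of D: Monday's run reads 0.1 % Q at 1.33 h, so this one reading puts the lag at about that long, shorter than τ. Then comes τ, then the asked 20 h. Slowest is the use of J, τ divided by the loading, 127 h, longer than the asked time, so in this flask Q should climb on a straight line to 15.8 %. Spring shortens a lag worth 1 point, less than the 2 points bar. Winter doubles the Z that τ counts, so it should double Q, while dusk acts on dissolved D, which may govern part of the turn. The pick here is winter.

The forecast gave 15.8 %, dusk as best and 28.5 % after dusk, holding that “the reaction is first order in J”; it parts from this reckoning on the best change.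

The flask gives 15.3 %, with winter best: it gains 15 points, more than dusk's 8.4 points and spring's 0.34 points. After dusk Q is 23.7 %.

    E.Z → Kj (k = 12.7 h⁻¹)
    J → G (k = 1.56 × 10⁻⁵ h⁻¹)
    J.Kj → X + Jo (k = 3.45 h⁻¹)
    E + Z → E.Z (k = 4.73 L mol⁻¹ h⁻¹)
    D ⇌ E, rate k5*(cs5 - [E]) while solid is left; crystals form when [E] > cs5 (solubility = 0.0990 M, k = 1.31 h⁻¹)
    J + Kj → J.Kj (k = 12.2 L mol⁻¹ h⁻¹)
    Jo → Z + Q (k = 16.7 h⁻¹)
    2 E.Z → E.Z2 (k = 4.01 L mol⁻¹ h⁻¹)

In the flask Z, the resting state of the round, holds 70.3 % of its charge at 20.0 h, and J is still 84.4 % then. Winter's Q is about twice the flask's, as τ reckons. The neighbouring flask, the same charge left until 72.0 h, tests the straight line: τ gives 56.8 %, and that flask holds 55.1 % Q.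

(The numbers in the tables stem from a simulated flask for substances that don't exist; scatter was added.)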